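## Analysis of the target

The target is a 2-hydroxychroman-4-one. Ring C is a cyclic hemiacetal (O1–C2) next to C3 and the C4 ketone, and it is fused to a fully substituted ring A (C5–OH, C6–OMe, C7–OH, C8–Me). C3 carries the carbinol carbon C9, which bears the 4-hydroxyphenyl ring B. There are three stereocenters: C3 (R) and C9 (S) form a syn aldol pair, and C2 (S) is a hemiacetal carbon trans to the C3 substituent. C2 equilibrates by ring–chain tautomerism, and C3 is alpha to the ketone and, in the open form, alpha to an aldehyde as well. The molecule is fragile in several ways. The β-hydroxy ketone can undergo retro-aldol cleavage or lose water. The hemiacetal can dehydrate to the chromone. The C9–O bond is benzylic and para to an oxygen, so acid can ionize it. The open hydroxy aldehyde can also reclose on O5 instead of O1. The second difficulty is ring A: all six carbons are substituted, four of them by oxygen functions that must be told apart, and the acyl carbon has to be attached without Friedel–Crafts conditions. The strategy rests on one feature of ring A. O1 sits on C8a and the acyl carbon C4 on the neighbouring C4a, these are the only two ring A positions that still need bonds, and the oxygen on C5 beside C4a can polarize a C4a≡C8a aryne.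

## Retrosynthetic reasoning

Target 32 is traced back to its tris-benzyl ether 31 by cutting three O–CH2Ph bonds. Hydrogenolysis is neutral, so the aldol and the hemiacetal see neither acid nor base once they are free. Acetal-type phenol protection is avoided because its removal needs acid strong enough to dehydrate the hemiacetal or ionize C9.

Compound 31 is opened at O1–C2 and at the C9 oxygen to give the acyclic ketone 29. In 29, C2 is a dimethyl acetal, C9–O carries a silyl group and the oxygen on C8a is the only free phenol. Because O5 is still benzylated, the forward ring closure can only take place on O1.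

Ketone 29 is cut at O1–C8a and at C4–C4a. This leads to the carboxylic acid 26, which already holds C2, C3, C4 and C9, and to the aryne 28, released from the silyl triflate 13. The cut is made here because these are the two adjacent ring A positions without a substituent from the arene precursor. One operation then joins the hexasubstituted ring to the chiral chain and creates the free phenol that later becomes O1. The forward reaction has to be regioselective (oxygen on C8a, carbon on C4a) and must not disturb C3.

Acid 26 is cut at C3–C9, an aldol bond. The syn relationship and the absolute configuration come from an auxiliary-controlled aldol between the acyl oxazolidinone 18 and aldehyde 19, giving 22. Imide 18 comes from ester 14 and oxazolidinone 16. The aldehyde carbon C2 travels as a dimethyl acetal so that no free β-dicarbonyl compound appears before the end.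

Silyl triflate 13 is traced to bromophenol 10 by a C–Si and an O–S disconnection (bromine–lithium exchange, O→C silyl shift, triflation). Bromophenol 10 comes from phenol 9 by substitution at the only free ring position.

Phenol 9 needs the C6 oxygen and a distinction between the C8a oxygen and its two neighbours. The C6–O bond is cut back to a formyl group (Dakin oxidation). In aldehyde 3 the hydroxyl para to the formyl group differs from the two ortho hydroxyls, and that para hydroxyl is the future C8a oxygen. Aldehyde 3 comes from the symmetric triol 1 by formylation.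

## Alternatives that were turned down

Alternative 1: Ring A is disconnected back to a four-membered ring, the squarate-derived cyclobutenone A1. On heating, A1 would open and reclose by a six-electron electrocyclization and tautomerize to phenol A2, in which every oxygen carries a different group.
- For: the oxygen pattern is differentiated by construction. On this point it is stronger than the present route, which depends on one regioselective mono-protection (step 2).
- Against: the key step makes none of the bonds that join ring A to the chain and sets no stereocenter. After A2 the acyl group still has to be brought to the position ortho to the phenol. The ethyl and isopropyl ethers that give the differentiation would have to be cleaved with boron halides, which the aldol, the hemiacetal and the C6 methyl ether would not survive.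
- Comparison: the squarate sequence is about as long as the arene route from 1. The chosen strategy spends its key step on the hard coupling and uses benzyl groups that leave under neutral conditions.

Alternative 2: C3–C4 and O–C9 are disconnected together, with the aldol masked as an isoxazoline. Oxidation of aldoxime A3 would generate a 1,3-dipole that adds across the tethered Z-alkene and gives the tricycle A4.
- For: one step forms two bonds and two rings and fixes C2, C3 and C9 relative to each other. In rings and stereocenters per step it is stronger than the chosen key step. A doubly ortho-substituted aryl dipole of this kind also resists dimerization.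
- Against: the absolute configuration depends on the acetal carbon of A3, a mixed O-aryl O-methyl acetal that must be made as one enantiomer and can anomerize. Unmasking needs N–O cleavage (for example Mo(CO)6) and then hydrolysis of a hindered, electron-rich aryl ketimine with acid, which endangers the β-hydroxy ketone and the C2 acetal.
- Comparison: the chosen route takes C3 and C9 from an auxiliary aldol of predictable sense and asks the coupling step only for regioselectivity.

Alternative 3: Ring C is disconnected at C3–C4 and O1–C2 as a hetero-Diels–Alder reaction. Irradiation of benzodioxinone A5 would release an acylketene-type heterodiene that adds to the E-enol ether A6 and gives the 2-ethoxychromanone A7.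
- For: ring C closes in the key step under neutral conditions with the right oxidation level at C2. It is stronger than the chosen strategy in ring formation and in avoiding basic fluoride near C3.
- Against: C3 would be set relative to C9 by facial induction from the allylic silyloxy center of an acyclic E-enol ether, where allylic strain gives only weak control, and this is the relationship that matters most. A5 needs a ring A salicylic acid with the same oxygen differentiation problem. The methoxymethyl groups of A7 need acid at the end.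
- Comparison: the chosen route fixes the C3/C9 relationship before the coupling and removes its protecting groups without acid.

Key step: step 14

Assumption: C2 is a hemiacetal carbon that equilibrates through the open hydroxy aldehyde; the 2,3-trans (2S) anomer drawn is taken to be the one favoured at equilibrium, so C2 is set under thermodynamic control and not by a reagent.

## Route

Step 1
Reactants: 1 2,4,6-trihydroxytoluene
Product: 3 2,4,6-trihydroxy-3-methylbenzaldehyde, via aryl iminium chloride 2 (not isolated)
Conditions: POCl3, DMF, EtOAc, 0 °C → rt; then H2O, 50 °C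
Reagents that add atoms: N,N-dimethylformamide CN(C)C=O; water O
Why: Vilsmeier–Haack formylation; the two free ring positions of 1 are equivalent, the first formyl group deactivates the ring against a second substitution, and hydrolysis of iminium salt 2 gives the aldehyde.

Step 2
Reactants: 3 2,4,6-trihydroxy-3-methylbenzaldehyde
Product: 4 2,6-dihydroxy-4-(methoxymethoxy)-3-methylbenzaldehyde
Conditions: MOMCl (1.0 equiv), iPr2NEt (1.1 equiv), THF, −20 → 0 °C
Reagents that add atoms: chloromethyl methyl ether COCCl
Why: Regioselective O-alkylation; the 4-hydroxyl is para to the formyl group, the most acidic and the only one not held in a hydrogen bond to the carbonyl oxygen, so one equivalent of electrophile with a weak amine base should take it first.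

Step 3
Reactants: 4 2,6-dihydroxy-4-(methoxymethoxy)-3-methylbenzaldehyde
Product: 5 2,6-bis(benzyloxy)-4-(methoxymethoxy)-3-methylbenzaldehyde
Conditions: BnBr (2.5 equiv), K2CO3, DMF, 50 °C
Reagents that add atoms: benzyl bromide BrCc1ccccc1
Why: Williamson etherification; carbonate in warm DMF overcomes the hydrogen bonding of the two ortho hydroxyls, the formyl group keeps the ring from C-alkylation, and the methoxymethyl ether is stable to base.

Step 4
Reactants: 5 2,6-bis(benzyloxy)-4-(methoxymethoxy)-3-methylbenzaldehyde
Product: 7 2,6-bis(benzyloxy)-4-(methoxymethoxy)-3-methylphenol, via aryl formate 6 (not isolated)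
Conditions: mCPBA, CH2Cl2, 0 °C → rt; aq. NaHCO3 wash; then K2CO3 (cat.), MeOH, 0 °C
Reagents that add atoms: 3-chloroperoxybenzoic acid OOC(=O)c1cccc(Cl)c1
Why: Dakin-type Baeyer–Villiger oxidation; the electron-rich trialkoxyaryl group migrates in preference to hydrogen, and mild methanolysis of formate 6 frees the phenol that becomes the C6 oxygen.

Step 5
Reactants: 7 2,6-bis(benzyloxy)-4-(methoxymethoxy)-3-methylphenol
Product: 8 1,3-bis(benzyloxy)-2-methoxy-5-(methoxymethoxy)-4-methylbenzene
Conditions: MeI, K2CO3, acetone, 56 °C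
Reagents that add atoms: iodomethane CI
Why: Williamson methylation of the only free phenol; the small electrophile tolerates the two flanking benzyloxy groups.

Step 6
Reactants: 8 1,3-bis(benzyloxy)-2-methoxy-5-(methoxymethoxy)-4-methylbenzene
Product: 9 3,5-bis(benzyloxy)-4-methoxy-2-methylphenol
Conditions: HCl (cat.), MeOH, 45 °C
Reagents that add atoms: none
Why: Acid-catalysed acetal exchange removes the methoxymethyl group, with methanol as solvent trapping the oxocarbenium ion before it can alkylate the ring; aryl benzyl and methyl ethers are stable to dilute HCl.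

Step 7
Reactants: 9 3,5-bis(benzyloxy)-4-methoxy-2-methylphenol
Product: 10 3,5-bis(benzyloxy)-2-bromo-4-methoxy-6-methylphenol
Conditions: NBS (1.0 equiv), CH2Cl2, −78 → −20 °C
Reagents that add atoms: N-bromosuccinimide O=C1CCC(=O)N1Br
Why: Electrophilic aromatic bromination at the only unsubstituted ring carbon, which is ortho to the hydroxyl and ortho and para to the benzyloxy groups; low temperature and one equivalent of reagent guard against oxidation to a quinone.

Step 8
Reactants: 10 3,5-bis(benzyloxy)-2-bromo-4-methoxy-6-methylphenol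
Product: 13 3,5-bis(benzyloxy)-4-methoxy-2-methyl-6-(trimethylsilyl)phenyl trifluoromethanesulfonate, via aryl trimethylsilyl ether 11 (not isolated), via lithium 2-silylphenoxide 12 (not isolated)
Conditions: (Me3Si)2NH, THF, 65 °C, then evaporation; n-BuLi, THF, −78 °C; Tf2O, −78 → 0 °C
Reagents that add atoms: hexamethyldisilazane C[Si](C)(C)N[Si](C)(C)C; trifluoromethanesulfonic anhydride O=S(=O)(OS(=O)(=O)C(F)(F)F)C(F)(F)F
Why: O-silylation, then bromine–lithium exchange and a 1,3 O→C silyl shift (retro-Brook rearrangement) driven by formation of the phenoxide, which is triflated in the same flask; exchange at −78 °C is much faster than any attack on the benzyl ethers.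

Step 9
Reactants: 14 methyl 3,3-dimethoxypropanoate
Product: 15 lithium 3,3-dimethoxypropanoate
Conditions: LiOH·H2O (1.0 equiv), THF/H2O, 0 °C → rt; evaporation, drying
Reagents that add atoms: lithium hydroxide [Li+].[OH-]
Why: Ester saponification; the acetal is stable to base, and isolating the salt avoids the free β,β-dialkoxy acid, which loses methanol easily.

Step 10
Reactants: 15 lithium 3,3-dimethoxypropanoate; 16 (S)-4-benzyloxazolidin-2-one
Product: 18 (S)-4-benzyl-3-(3,3-dimethoxypropanoyl)oxazolidin-2-one, via mixed pivalic anhydride 17 (not isolated)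
Conditions: PivCl, THF, −20 °C; then 16, LiCl, Et3N, −20 °C → rt
Reagents that add atoms: none
Why: N-acylation of the oxazolidinone through a mixed anhydride under LiCl/Et3N activation; the nitrogen attacks the less hindered carbonyl group of 17.

Step 11
Reactants: 18 (S)-4-benzyl-3-(3,3-dimethoxypropanoyl)oxazolidin-2-one; 19 4-(benzyloxy)benzaldehyde
Product: 22 (S)-4-benzyl-3-[(2R,3S)-3-[4-(benzyloxy)phenyl]-2-(dimethoxymethyl)-3-hydroxypropanoyl]oxazolidin-2-one, via Z-boron enolate 20 (not isolated), via boron aldolate 21 (not isolated)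
Conditions: Bu2BOTf, iPr2NEt, CH2Cl2, −78 → 0 °C; 19, −78 → 0 °C; pH 7 buffer, MeOH, 30% H2O2, 0 °C
Reagents that add atoms: none
Why: Evans syn aldol reaction; the Z-boron enolate 20 reacts through a chair Zimmerman–Traxler transition state in which the benzyl group of the auxiliary shields one enolate face, which sets C3 and C9 as the syn pair with the (2R,3S) configuration of the target; a covalent boron enolate is not expected to expel the β-methoxy group.

Step 12
Reactants: 22 (S)-4-benzyl-3-[(2R,3S)-3-[4-(benzyloxy)phenyl]-2-(dimethoxymethyl)-3-hydroxypropanoyl]oxazolidin-2-one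
Product: 24 (2R,3S)-3-[4-(benzyloxy)phenyl]-2-(dimethoxymethyl)-3-hydroxypropanoic acid, via lithium peroxycarboxylate 23 (not isolated)
Conditions: LiOH, 30% H2O2, THF/H2O, 0 °C; aq. Na2SO3; HCl to pH 4, 0 °C
Reagents that add atoms: hydrogen peroxide OO
Why: Hydroperoxide cleavage of the auxiliary; the hydroperoxide anion attacks the exocyclic carbonyl group selectively, sulfite reduces peroxycarboxylate 23, and acidifying only to pH 4 in the cold keeps the acetal; the free β-hydroxy imide is cleaved here because the silylated one would be much more hindered.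

Step 13
Reactants: 24 (2R,3S)-3-[4-(benzyloxy)phenyl]-2-(dimethoxymethyl)-3-hydroxypropanoic acid
Product: 26 (2R,3S)-3-[4-(benzyloxy)phenyl]-3-[(tert-butyldimethylsilyl)oxy]-2-(dimethoxymethyl)propanoic acid, via silyl ester 25 (not isolated)
Conditions: TBSOTf (2.5 equiv), 2,6-lutidine, CH2Cl2, −78 → 0 °C; then K2CO3, THF/H2O, rt; pH 4–5
Reagents that add atoms: tert-butyldimethylsilyl trifluoromethanesulfonate CC(C)(C)[Si](C)(C)OS(=O)(=O)C(F)(F)F
Why: Silylation of the hydroxyl and carboxyl groups, then selective hydrolysis of the labile silyl ester 25 by aqueous carbonate; at low temperature O-silylation should outrun activation of the acetal by the silyl triflate.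

Step 14
Reactants: 26 (2R,3S)-3-[4-(benzyloxy)phenyl]-3-[(tert-butyldimethylsilyl)oxy]-2-(dimethoxymethyl)propanoic acid; 13 3,5-bis(benzyloxy)-4-methoxy-2-methyl-6-(trimethylsilyl)phenyl trifluoromethanesulfonate
Product: 29 (2R,3S)-1-[2,4-bis(benzyloxy)-6-hydroxy-3-methoxy-5-methylphenyl]-3-[4-(benzyloxy)phenyl]-3-[(tert-butyldimethylsilyl)oxy]-2-(dimethoxymethyl)propan-1-one, via cesium carboxylate 27 (not isolated), via aryne 28 (not isolated)
Conditions: Cs2CO3 (0.5 equiv), MeOH, rt, evaporation, PhMe azeotrope; 13 (1.5 equiv), CsF (3 equiv), THF, 70 °C, sealed tube; aq. NH4Cl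
Reagents that add atoms: none
Why: Fluoride attacks the trimethylsilyl group of 13 and triflate leaves, which gives aryne 28 with its triple bond between C4a and C8a. A carboxylate oxygen of 27 adds to C8a, and the aryl anion left on C4a attacks the carbonyl carbon of the aryl ester just formed through a four-membered alkoxide that opens to the cesium phenoxide of 29, so that O1–C8a and C4–C4a are made in one operation. The closest known reaction type is the fluoride-induced insertion of arynes into the C–O bond of carboxylic acids to give ortho-hydroxyaryl ketones, formally an intermolecular anionic Fries rearrangement. No ring is closed and no stereocenter is created; C3 and C9 come in unchanged from 26. The step needs regioselectivity, and the benzyloxy group on C5 supplies it: its inductive pull makes the remote carbon C8a the electrophilic end of the aryne and places the developing negative charge on C4a next to that oxygen, against which the C8 methyl group has only a small steric effect. The step also needs acyl transfer to outrun protonation of the aryl anion, which is why the acid is used as its dry, preformed cesium salt in an aprotic solvent with no other proton source. The configuration at C3 is helped by the ketone being born as a 2-acylphenoxide, a vinylogous carboxylate whose carbonyl group acidifies the alpha hydrogen only weakly, and by running at the lowest temperature that still releases the aryne.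

Step 15
Reactants: 29 (2R,3S)-1-[2,4-bis(benzyloxy)-6-hydroxy-3-methoxy-5-methylphenyl]-3-[4-(benzyloxy)phenyl]-3-[(tert-butyldimethylsilyl)oxy]-2-(dimethoxymethyl)propan-1-one
Product: 31 (2S,3R)-5,7-bis(benzyloxy)-3-[(S)-[4-(benzyloxy)phenyl](hydroxy)methyl]-2-hydroxy-6-methoxy-8-methyl-2,3-dihydro-4H-chromen-4-one, via 2-methoxychromanone 30 (not isolated)
Conditions: 48% aq. HF, MeCN, 0 °C → rt; aq. NaHCO3
Reagents that add atoms: water O
Why: Acid-mediated acetal exchange and desilylation; the acetal ionizes and the only free phenol, on C8a, closes the six-membered ring onto the oxocarbenium ion to give 30, HF cleaves the Si–O bond, and excess water exchanges the methyl acetal for the hemiacetal; O5 is still benzylated, so closure can only give the O1 isomer, and C2 settles under thermodynamic control.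

Step 16
Reactants: 31 (2S,3R)-5,7-bis(benzyloxy)-3-[(S)-[4-(benzyloxy)phenyl](hydroxy)methyl]-2-hydroxy-6-methoxy-8-methyl-2,3-dihydro-4H-chromen-4-one
Product: 32 (2S,3R)-2,5,7-trihydroxy-3-[(S)-hydroxy(4-hydroxyphenyl)methyl]-6-methoxy-8-methyl-2,3-dihydro-4H-chromen-4-one
Conditions: H2 (1 atm), 10% Pd/C, EtOAc, rt
Reagents that add atoms: none
Why: Hydrogenolysis of the three aryl benzyl ethers under neutral conditions; aryl O–CH2Ph bonds are cleaved much faster than the secondary benzylic C9–OH bond or the hydrogen-bonded aryl ketone is reduced, and the product is isolated by filtration without acid or base.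

## Compound list

1 | 2,4,6-trihydroxytoluene | Cc1c(O)cc(O)cc1O | starting material
2 | N-methyl-N-[(2,4,6-trihydroxy-3-methylphenyl)methylidene]methanaminium chloride | C[N+](C)=Cc1c(O)cc(O)c(C)c1O.[Cl-] | intermediate
3 | 2,4,6-trihydroxy-3-methylbenzaldehyde | O=Cc1c(O)cc(O)c(C)c1O | intermediate
4 | 2,6-dihydroxy-4-(methoxymethoxy)-3-methylbenzaldehyde | O=Cc1c(O)cc(OCOC)c(C)c1O | intermediate
5 | 2,6-bis(benzyloxy)-4-(methoxymethoxy)-3-methylbenzaldehyde | O=Cc1c(OCc2ccccc2)cc(OCOC)c(C)c1OCc1ccccc1 | intermediate
6 | 2,6-bis(benzyloxy)-4-(methoxymethoxy)-3-methylphenyl formate | O=COc1c(OCc2ccccc2)cc(OCOC)c(C)c1OCc1ccccc1 | intermediate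
7 | 2,6-bis(benzyloxy)-4-(methoxymethoxy)-3-methylphenol | Oc1c(OCc2ccccc2)cc(OCOC)c(C)c1OCc1ccccc1 | intermediate
8 | 1,3-bis(benzyloxy)-2-methoxy-5-(methoxymethoxy)-4-methylbenzene | COc1c(OCc2ccccc2)cc(OCOC)c(C)c1OCc1ccccc1 | intermediate
9 | 3,5-bis(benzyloxy)-4-methoxy-2-methylphenol | COc1c(OCc2ccccc2)cc(O)c(C)c1OCc1ccccc1 | intermediate
10 | 3,5-bis(benzyloxy)-2-bromo-4-methoxy-6-methylphenol | COc1c(OCc2ccccc2)c(Br)c(O)c(C)c1OCc1ccccc1 | intermediate
11 | [3,5-bis(benzyloxy)-2-bromo-4-methoxy-6-methylphenoxy]trimethylsilane | COc1c(OCc2ccccc2)c(Br)c(O[Si](C)(C)C)c(C)c1OCc1ccccc1 | intermediate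
12 | lithium 3,5-bis(benzyloxy)-4-methoxy-2-methyl-6-(trimethylsilyl)phenoxide | [Li+].COc1c(OCc2ccccc2)c([Si](C)(C)C)c([O-])c(C)c1OCc1ccccc1 | intermediate
13 | 3,5-bis(benzyloxy)-4-methoxy-2-methyl-6-(trimethylsilyl)phenyl trifluoromethanesulfonate | COc1c(OCc2ccccc2)c(C)c(OS(=O)(=O)C(F)(F)F)c([Si](C)(C)C)c1OCc1ccccc1 | intermediate
14 | methyl 3,3-dimethoxypropanoate | COC(=O)CC(OC)OC | starting material
15 | lithium 3,3-dimethoxypropanoate | [Li+].[O-]C(=O)CC(OC)OC | intermediate
16 | (S)-4-benzyloxazolidin-2-one | O=C1OC[C@H](Cc2ccccc2)N1 | starting material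
17 | 3,3-dimethoxypropanoic pivalic anhydride | CC(C)(C)C(=O)OC(=O)CC(OC)OC | intermediate
18 | (S)-4-benzyl-3-(3,3-dimethoxypropanoyl)oxazolidin-2-one | O=C1OC[C@H](Cc2ccccc2)N1C(=O)CC(OC)OC | intermediate
19 | 4-(benzyloxy)benzaldehyde | O=Cc1ccc(OCc2ccccc2)cc1 | starting material
20 | dibutyl{[(1Z)-1-[(4S)-4-benzyl-2-oxooxazolidin-3-yl]-3,3-dimethoxyprop-1-en-1-yl]oxy}borane | CCCCB(CCCC)O/C(=C\C(OC)OC)N1[C@@H](Cc2ccccc2)COC1=O | intermediate
21 | (S)-4-benzyl-3-[(2R,3S)-3-[4-(benzyloxy)phenyl]-3-[(dibutylboranyl)oxy]-2-(dimethoxymethyl)propanoyl]oxazolidin-2-one | O=C1OC[C@H](Cc2ccccc2)N1C(=O)[C@H]([C@H](OB(CCCC)CCCC)c1ccc(OCc2ccccc2)cc1)C(OC)OC | intermediate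
22 | (S)-4-benzyl-3-[(2R,3S)-3-[4-(benzyloxy)phenyl]-2-(dimethoxymethyl)-3-hydroxypropanoyl]oxazolidin-2-one | O=C1OC[C@H](Cc2ccccc2)N1C(=O)[C@H]([C@H](O)c1ccc(OCc2ccccc2)cc1)C(OC)OC | intermediate
23 | lithium (2R,3S)-3-[4-(benzyloxy)phenyl]-2-(dimethoxymethyl)-3-hydroxypropaneperoxoate | [Li+].[O-]OC(=O)[C@H]([C@H](O)c1ccc(OCc2ccccc2)cc1)C(OC)OC | intermediate
24 | (2R,3S)-3-[4-(benzyloxy)phenyl]-2-(dimethoxymethyl)-3-hydroxypropanoic acid | OC(=O)[C@H]([C@H](O)c1ccc(OCc2ccccc2)cc1)C(OC)OC | intermediate
25 | tert-butyldimethylsilyl (2R,3S)-3-[4-(benzyloxy)phenyl]-3-[(tert-butyldimethylsilyl)oxy]-2-(dimethoxymethyl)propanoate | CC(C)(C)[Si](C)(C)OC(=O)[C@H]([C@H](O[Si](C)(C)C(C)(C)C)c1ccc(OCc2ccccc2)cc1)C(OC)OC | intermediate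
26 | (2R,3S)-3-[4-(benzyloxy)phenyl]-3-[(tert-butyldimethylsilyl)oxy]-2-(dimethoxymethyl)propanoic acid | OC(=O)[C@H]([C@H](O[Si](C)(C)C(C)(C)C)c1ccc(OCc2ccccc2)cc1)C(OC)OC | intermediate
27 | cesium (2R,3S)-3-[4-(benzyloxy)phenyl]-3-[(tert-butyldimethylsilyl)oxy]-2-(dimethoxymethyl)propanoate | [Cs+].[O-]C(=O)[C@H]([C@H](O[Si](C)(C)C(C)(C)C)c1ccc(OCc2ccccc2)cc1)C(OC)OC | intermediate
28 | 3,5-bis(benzyloxy)-4-methoxy-6-methyl-1,2-didehydrobenzene | COC1=C(OCc2ccccc2)C#CC(C)=C1OCc1ccccc1 | intermediate
29 | (2R,3S)-1-[2,4-bis(benzyloxy)-6-hydroxy-3-methoxy-5-methylphenyl]-3-[4-(benzyloxy)phenyl]-3-[(tert-butyldimethylsilyl)oxy]-2-(dimethoxymethyl)propan-1-one | COc1c(OCc2ccccc2)c(C)c(O)c(c1OCc1ccccc1)C(=O)[C@H]([C@H](O[Si](C)(C)C(C)(C)C)c1ccc(OCc2ccccc2)cc1)C(OC)OC | intermediate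
30 | (3R)-5,7-bis(benzyloxy)-3-[(S)-[4-(benzyloxy)phenyl][(tert-butyldimethylsilyl)oxy]methyl]-2,6-dimethoxy-8-methyl-2,3-dihydro-4H-chromen-4-one (both C2 epimers) | COc1c(OCc2ccccc2)c(C)c2c(c1OCc1ccccc1)C(=O)[C@H]([C@H](O[Si](C)(C)C(C)(C)C)c1ccc(OCc3ccccc3)cc1)C(OC)O2 | intermediate
31 | (2S,3R)-5,7-bis(benzyloxy)-3-[(S)-[4-(benzyloxy)phenyl](hydroxy)methyl]-2-hydroxy-6-methoxy-8-methyl-2,3-dihydro-4H-chromen-4-one | COc1c(OCc2ccccc2)c(C)c2c(c1OCc1ccccc1)C(=O)[C@H]([C@H](O)c1ccc(OCc3ccccc3)cc1)[C@@H](O)O2 | intermediate
32 | (2S,3R)-2,5,7-trihydroxy-3-[(S)-hydroxy(4-hydroxyphenyl)methyl]-6-methoxy-8-methyl-2,3-dihydro-4H-chromen-4-one | COc1c(O)c(C)c2c(c1O)C(=O)[C@H]([C@H](O)c1ccc(O)cc1)[C@@H](O)O2 | target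

## Step count and least certain steps

Total: 16 steps. Longest linear sequence: 11 steps (steps 1–8, then 14–16). The acid branch (steps 9–13) has 5 steps.

**Step 14 (key step).** The aryl anion may be protonated, or may remove the alpha hydrogen of the newly formed aryl ester, faster than it attacks the hindered ester carbonyl group. That would give simple O-arylation and, through the ester enolate, loss of the C3 configuration or elimination of the silyloxy group. Basic fluoride at 70 °C could also epimerize C3 or trigger β-elimination in the product, and some carboxylate may add at the other aryne carbon. Fallback: it sets out from bromophenol 10 and acid 26. Esterification (DCC, DMAP, CH2Cl2) gives 3,5-bis(benzyloxy)-2-bromo-4-methoxy-6-methylphenyl (2R,3S)-3-[4-(benzyloxy)phenyl]-3-[(tert-butyldimethylsilyl)oxy]-2-(dimethoxymethyl)propanoate F1. Bromine–lithium exchange with n-BuLi in THF at −100 °C generates the same ortho-acyloxy aryl anion without an aryne and without fluoride, and the anionic Fries-type 1,3 O→C acyl shift gives the phenoxide of 29. This is regiochemically unambiguous, and the route is rejoined at 29.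

**Step 11.** The boron triflate may ionize the dimethyl acetal, or the enolate may lose methoxide, so that enolization of 18 is incomplete or gives an unsaturated imide; the electron-rich aldehyde 19 is also a slow partner. Fallback: it sets out from 16.
- Acylation (n-BuLi, crotonyl chloride) gives (S)-4-benzyl-3-[(E)-but-2-enoyl]oxazolidin-2-one F2.
- Its boron dienolate (Bu2BOTf, Et3N) reacts with 19 at the alpha carbon in the same Evans syn sense and gives (S)-4-benzyl-3-[(2S)-2-[(S)-[4-(benzyloxy)phenyl](hydroxy)methyl]but-3-enoyl]oxazolidin-2-one F3.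
- Silylation (TBSOTf, 2,6-lutidine) gives the tert-butyldimethylsilyl ether of the vinyl aldol F4.
- Ozonolysis (O3, CH2Cl2/MeOH, −78 °C; Me2S) gives (S)-4-benzyl-3-[(2R,3S)-3-[4-(benzyloxy)phenyl]-3-[(tert-butyldimethylsilyl)oxy]-2-formylpropanoyl]oxazolidin-2-one F5.
- F5 is converted at once (HC(OMe)3, PPTS, MeOH) into (S)-4-benzyl-3-[(2R,3S)-3-[4-(benzyloxy)phenyl]-3-[(tert-butyldimethylsilyl)oxy]-2-(dimethoxymethyl)propanoyl]oxazolidin-2-one F6.
- LiOH/H2O2 cleaves the auxiliary, and the route is rejoined at 26.

**Step 15.** Desilylation of the hindered benzylic ether is slow, so the freed hemiacetal stays in acid for a long time. It may lose water to the chromone, C9 may ionize, or C3 may epimerize through the open enol. Fallback: it sets out from 29 and separates the three events. Camphorsulfonic acid (cat.) in toluene over 4 Å molecular sieves closes the ring without water and gives 30, which is isolated. HF·pyridine in THF/pyridine removes the silyl group and gives (3R)-5,7-bis(benzyloxy)-3-[(S)-[4-(benzyloxy)phenyl](hydroxy)methyl]-2,6-dimethoxy-8-methyl-2,3-dihydro-4H-chromen-4-one F7. Brief hydrolysis of the methyl acetal (PPTS, acetone/H2O, 40 °C) then leads back to 31.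

**Step 16.** The catalyst may over-reduce the molecule: hydrogenolysis of the benzylic C9–O bond once the para oxygen is free, or reduction of the open aldehyde form. Fallback: it sets out from 29, which is closed to 30 as above. Hydrogenolysis (H2, Pd/C, EtOAc) is carried out on 30, where C9 is silylated and C2 is locked as the methyl acetal, to give (3R)-3-[(S)-[(tert-butyldimethylsilyl)oxy](4-hydroxyphenyl)methyl]-5,7-dihydroxy-2,6-dimethoxy-8-methyl-2,3-dihydro-4H-chromen-4-one F8. Aqueous HF in MeCN then removes the silyl group and hydrolyses the acetal to give 32 directly. The price is that the last acid step runs with O5 free, so ring opening and reclosure on O5 becomes possible; that is why this order is the fallback and not the main line.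

**Step 2.** Alkylation may be incompletely regioselective, with some reaction at an ortho hydroxyl or twofold alkylation, because the two ortho hydroxyls are not both chelated at the same moment. Fallback: it sets out from 3 and replaces acidity control by steric control at a hydroquinone.
- Exhaustive benzylation (BnBr, K2CO3, DMF) gives 2,4,6-tris(benzyloxy)-3-methylbenzaldehyde F9.
- Baeyer–Villiger oxidation (mCPBA) gives 2,4,6-tris(benzyloxy)-3-methylphenyl formate F10, and methanolysis gives 2,4,6-tris(benzyloxy)-3-methylphenol F11.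
- Oxidation with PhI(OAc)2 in MeCN/H2O expels the para benzyl group and gives 3,5-bis(benzyloxy)-2-methyl-1,4-benzoquinone F12.
- Na2S2O4 reduces it to 3,5-bis(benzyloxy)-2-methylbenzene-1,4-diol F13.
- TIPSCl and imidazole silylate only the hydroxyl flanked by methyl and hydrogen and give 2,6-bis(benzyloxy)-3-methyl-4-[(triisopropylsilyl)oxy]phenol F14.
- MeI and K2CO3 methylate the hindered hydroxyl and give [3,5-bis(benzyloxy)-4-methoxy-2-methylphenoxy]triisopropylsilane F15.
- Bu4NF removes the silyl group, and the route is rejoined at 9.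

## Further compounds

F1 | step 14 | 3,5-bis(benzyloxy)-2-bromo-4-methoxy-6-methylphenyl (2R,3S)-3-[4-(benzyloxy)phenyl]-3-[(tert-butyldimethylsilyl)oxy]-2-(dimethoxymethyl)propanoate | COc1c(OCc2ccccc2)c(Br)c(OC(=O)[C@H]([C@H](O[Si](C)(C)C(C)(C)C)c2ccc(OCc3ccccc3)cc2)C(OC)OC)c(C)c1OCc1ccccc1
F2 | step 11 | (S)-4-benzyl-3-[(E)-but-2-enoyl]oxazolidin-2-one | C/C=C/C(=O)N1[C@@H](Cc2ccccc2)COC1=O
F3 | step 11 | (S)-4-benzyl-3-[(2S)-2-[(S)-[4-(benzyloxy)phenyl](hydroxy)methyl]but-3-enoyl]oxazolidin-2-one | O=C1OC[C@H](Cc2ccccc2)N1C(=O)[C@H]([C@H](O)c1ccc(OCc2ccccc2)cc1)C=C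
F4 | step 11 | (S)-4-benzyl-3-[(2S)-2-[(S)-[4-(benzyloxy)phenyl][(tert-butyldimethylsilyl)oxy]methyl]but-3-enoyl]oxazolidin-2-one | O=C1OC[C@H](Cc2ccccc2)N1C(=O)[C@H]([C@H](O[Si](C)(C)C(C)(C)C)c1ccc(OCc2ccccc2)cc1)C=C
F5 | step 11 | (S)-4-benzyl-3-[(2R,3S)-3-[4-(benzyloxy)phenyl]-3-[(tert-butyldimethylsilyl)oxy]-2-formylpropanoyl]oxazolidin-2-one | O=C1OC[C@H](Cc2ccccc2)N1C(=O)[C@H]([C@H](O[Si](C)(C)C(C)(C)C)c1ccc(OCc2ccccc2)cc1)C=O
F6 | step 11 | (S)-4-benzyl-3-[(2R,3S)-3-[4-(benzyloxy)phenyl]-3-[(tert-butyldimethylsilyl)oxy]-2-(dimethoxymethyl)propanoyl]oxazolidin-2-one | O=C1OC[C@H](Cc2ccccc2)N1C(=O)[C@H]([C@H](O[Si](C)(C)C(C)(C)C)c1ccc(OCc2ccccc2)cc1)C(OC)OC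
F7 | step 15 | (3R)-5,7-bis(benzyloxy)-3-[(S)-[4-(benzyloxy)phenyl](hydroxy)methyl]-2,6-dimethoxy-8-methyl-2,3-dihydro-4H-chromen-4-one (both C2 epimers) | COc1c(OCc2ccccc2)c(C)c2c(c1OCc1ccccc1)C(=O)[C@H]([C@H](O)c1ccc(OCc3ccccc3)cc1)C(OC)O2
F8 | step 16 | (3R)-3-[(S)-[(tert-butyldimethylsilyl)oxy](4-hydroxyphenyl)methyl]-5,7-dihydroxy-2,6-dimethoxy-8-methyl-2,3-dihydro-4H-chromen-4-one (both C2 epimers) | COc1c(O)c(C)c2c(c1O)C(=O)[C@H]([C@H](O[Si](C)(C)C(C)(C)C)c1ccc(O)cc1)C(OC)O2
F9 | step 2 | 2,4,6-tris(benzyloxy)-3-methylbenzaldehyde | O=Cc1c(OCc2ccccc2)cc(OCc2ccccc2)c(C)c1OCc1ccccc1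
F10 | step 2 | 2,4,6-tris(benzyloxy)-3-methylphenyl formate | O=COc1c(OCc2ccccc2)cc(OCc2ccccc2)c(C)c1OCc1ccccc1
F11 | step 2 | 2,4,6-tris(benzyloxy)-3-methylphenol | Oc1c(OCc2ccccc2)cc(OCc2ccccc2)c(C)c1OCc1ccccc1
F12 | step 2 | 3,5-bis(benzyloxy)-2-methylcyclohexa-2,5-diene-1,4-dione | O=C1C=C(OCc2ccccc2)C(=O)C(OCc2ccccc2)=C1C
F13 | step 2 | 3,5-bis(benzyloxy)-2-methylbenzene-1,4-diol | Cc1c(O)cc(OCc2ccccc2)c(O)c1OCc1ccccc1
F14 | step 2 | 2,6-bis(benzyloxy)-3-methyl-4-[(triisopropylsilyl)oxy]phenol | Cc1c(O[Si](C(C)C)(C(C)C)C(C)C)cc(OCc2ccccc2)c(O)c1OCc1ccccc1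
F15 | step 2 | [3,5-bis(benzyloxy)-4-methoxy-2-methylphenoxy]triisopropylsilane | COc1c(OCc2ccccc2)cc(O[Si](C(C)C)(C(C)C)C(C)C)c(C)c1OCc1ccccc1
A1 | alternative 1 | 4-(1-ethoxyethenyl)-4-methoxy-2-methyl-3-(propan-2-yloxy)cyclobut-2-en-1-one | CC1=C(OC(C)C)C(OC)(C(=C)OCC)C1=O
A2 | alternative 1 | 5-ethoxy-4-methoxy-2-methyl-3-(propan-2-yloxy)phenol | Cc1c(O)cc(OCC)c(OC)c1OC(C)C
A3 | alternative 2 | 2-{[(1S,2Z)-3-{4-[(tert-butyldimethylsilyl)oxy]phenyl}-1-methoxyprop-2-en-1-yl]oxy}-5-methoxy-4,6-bis(methoxymethoxy)-3-methylbenzaldehyde oxime | COc1c(OCOC)c(C)c(O[C@H](OC)/C=C\c2ccc(O[Si](C)(C)C(C)(C)C)cc2)c(C=NO)c1OCOC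
A4 | alternative 2 | chromanone-fused 2-isoxazoline with C2 methoxy, C9 aryl (silyl-protected) and bis(methoxymethyl)-protected ring A, C2, C3 and C9 as in the target | COc1c(OCOC)c(C)c2c(c1OCOC)C(=NO3)[C@H]([C@H]3c1ccc(O[Si](C)(C)C(C)(C)C)cc1)[C@@H](OC)O2
A5 | alternative 3 | 6-methoxy-5,7-bis(methoxymethoxy)-2,2,8-trimethyl-4H-1,3-benzodioxin-4-one | COc1c(OCOC)c(C)c2OC(C)(C)OC(=O)c2c1OCOC
A6 | alternative 3 | tert-butyl{4-[(1S,2E)-1-[(tert-butyldimethylsilyl)oxy]-3-ethoxyprop-2-en-1-yl]phenoxy}dimethylsilane | CCO/C=C/[C@H](O[Si](C)(C)C(C)(C)C)c1ccc(O[Si](C)(C)C(C)(C)C)cc1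
A7 | alternative 3 | (2S,3R)-3-[(S)-[(tert-butyldimethylsilyl)oxy]{4-[(tert-butyldimethylsilyl)oxy]phenyl}methyl]-2-ethoxy-6-methoxy-5,7-bis(methoxymethoxy)-8-methyl-2,3-dihydro-4H-chromen-4-one | COc1c(OCOC)c(C)c2c(c1OCOC)C(=O)[C@H]([C@H](O[Si](C)(C)C(C)(C)C)c1ccc(O[Si](C)(C)C(C)(C)C)cc1)[C@@H](OCC)O2
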